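## Retrosynthetic overview

1. The C40 polyene is cut at C11'=C12' and C11=C12: two Wittig olefinations join a C10 bis(phosphonium) salt to an ε-end C15 aldehyde and to a trihydroxy C15 aldehyde.
2. The trihydroxy C15 aldehyde comes from acetylide addition of (E)-3-methylpent-2-en-4-yn-1-ol to a bridged 3,5-carbonate ketone (C6–C7 bond, attack anti to the bridge sets C6), with alkyne-to-E-alkene reduction and carbonate removal in the same pot.
3. The bridged carbonate ketone comes from an anodic cyclisation of a tert-butyl carbonate onto a silyl enol ether made from (4R,6R)-actinol (C5–O bond; C3 controls C5).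
4. The ε-end C15 aldehyde comes from (R)-α-ionone by chain extension, allylic oxidation, C6'-controlled ketone reduction and nitrile-to-aldehyde reduction.
5. Rings: both carbocycles are bought. The only ring made is the temporary 1,3-dioxan-2-one (step 3), opened again in step 4.

Assumption: (4R,6R)-actinol, enantiopure (R)-α-ionone, (E)-3-methylpent-2-en-4-yn-1-ol and the C10 dialdehyde are bought. Positions are given in carotenoid numbering (C1–C20, C1'–C20').

## Route

Step 1
Reactants: 1 (4R,6R)-4-hydroxy-2,2,6-trimethylcyclohexan-1-one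
Product: 2 tert-butyl (1R,5R)-3,3,5-trimethyl-4-oxocyclohexyl carbonate
Conditions: Boc2O, DMAP (cat.), Et3N, CH2Cl2, 0 °C → rt
Reagents that add atoms: di-tert-butyl dicarbonate, CC(C)(C)OC(=O)OC(=O)OC(C)(C)C
Why: DMAP-catalysed O-acylation (carbonate formation) of the secondary alcohol installs the tether that later delivers oxygen to C5, and the bought C3 stereocentre is not touched.

Step 2
Reactants: 2 tert-butyl (1R,5R)-3,3,5-trimethyl-4-oxocyclohexyl carbonate
Product: 4 tert-butyl [(1R)-4-(tert-butyldimethylsilyloxy)-3,5,5-trimethylcyclohex-3-en-1-yl] carbonate, via lithium enolate 3 (not isolated)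
Conditions: LiN(i-Pr)2, THF, −78 °C; TBSOTf, −78 → 0 °C; aq. NaHCO3
Reagents that add atoms: tert-butyldimethylsilyl trifluoromethanesulfonate, CC(C)(C)[Si](C)(C)OS(=O)(=O)C(F)(F)F
Why: The ketone has a single α-hydrogen, so enolisation and O-silylation (silyl enol ether formation) give one tetrasubstituted enol ether; the methyl-bearing centre is erased on purpose and is reset in step 3.

Step 3
Reactants: 4 tert-butyl [(1R)-4-(tert-butyldimethylsilyloxy)-3,5,5-trimethylcyclohex-3-en-1-yl] carbonate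
Product: 6 (1S,5S)-1,7,7-trimethyl-2,4-dioxabicyclo[3.3.1]nonane-3,8-dione, via tert-butoxydioxanylium cation 5 (not isolated)
Conditions: undivided cell, reticulated vitreous carbon anode, Pt cathode, constant current (2.2 F/mol), n-Bu4NPF6, 2,6-lutidine, MeOH (5 equiv), CH2Cl2/(CF3)2CHOH 9:1, 0 °C
Reagents that add atoms: none
Why: Proposed new method: anodic one-electron oxidation of the silyl enol ether gives a radical cation whose β-carbon (C5) is trapped through a six-membered transition state by the carbonyl oxygen of the axial tert-butyl carbonate, after which oxidation of the α-silyloxy radical, transfer of the silyl group to methanol and loss of 2-methylpropene from the dioxanylium ion give the bridged cyclic carbonate, so the new C5–O bond can only form on the face of the C3 oxygen (3,5-cis, 5S); the closest known reaction types are anodic cyclisations of enol-ether radical cations onto tethered oxygen nucleophiles and the iodocyclisation of homoallylic tert-butyl carbonates.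

Step 4
Reactants: 6 (1S,5S)-1,7,7-trimethyl-2,4-dioxabicyclo[3.3.1]nonane-3,8-dione; 7 (2E)-3-methylpent-2-en-4-yn-1-ol
Product: 10 (1R,2S,4S)-1-[(1E,3E)-5-hydroxy-3-methylpenta-1,3-dien-1-yl]-2,6,6-trimethylcyclohexane-1,2,4-triol, via dilithio enynolate 8 (not isolated), via dilithium alkoxide adduct 9 (not isolated)
Conditions: 7 (2.2 equiv), n-BuLi (4.4 equiv), THF, −78 → −20 °C; 6, −78 °C, 1 h; then NaAlH2(OCH2CH2OMe)2 (6 equiv), −78 °C → rt; aq. KNaC4H4O6
Reagents that add atoms: none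
Why: 1,2-Addition of the lithium acetylide to the non-enolisable ketone occurs from the face opposite the carbonate bridge (the bridge and the endo methyl block the other face), which sets C6 with all three oxygens cis, and in the same pot alkoxide-directed trans-hydroalumination of the propargylic alkoxide gives the 7E alkene while hydride reduces the carbonate off as methanol.

Step 5
Reactants: 10 (1R,2S,4S)-1-[(1E,3E)-5-hydroxy-3-methylpenta-1,3-dien-1-yl]-2,6,6-trimethylcyclohexane-1,2,4-triol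
Product: 11 (2E,4E)-3-methyl-5-[(1R,2S,4S)-1,2,4-trihydroxy-2,6,6-trimethylcyclohexyl]penta-2,4-dienal
Conditions: Cu(MeCN)4OTf (5 mol%), 2,2'-bipyridine (5 mol%), TEMPO (5 mol%), N-methylimidazole (10 mol%), air, MeCN, rt
Reagents that add atoms: none
Why: Cu/TEMPO aerobic alcohol oxidation is selective for the primary allylic alcohol over the secondary and tertiary hydroxyls, does not cleave the vicinal diol and keeps the diene geometry.

Step 6
Reactants: 12 (3E)-4-[(1R)-2,6,6-trimethylcyclohex-2-en-1-yl]but-3-en-2-one ((R)-α-ionone)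
Product: 13 (2E,4E)-3-methyl-5-[(1R)-2,6,6-trimethylcyclohex-2-en-1-yl]penta-2,4-dienenitrile
Conditions: (EtO)2P(O)CH2CN, NaH, THF, 0 °C → rt; minor 2Z isomer removed by chromatography
Reagents that add atoms: diethyl cyanomethylphosphonate, N#CCP(=O)(OCC)OCC
Why: Horner–Wadsworth–Emmons olefination of the methyl ketone gives mainly the E dienenitrile and leaves C6' untouched.

Step 7
Reactants: 13 (2E,4E)-3-methyl-5-[(1R)-2,6,6-trimethylcyclohex-2-en-1-yl]penta-2,4-dienenitrile
Product: 14 (2E,4E)-3-methyl-5-[(1R)-2,6,6-trimethyl-4-oxocyclohex-2-en-1-yl]penta-2,4-dienenitrile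
Conditions: Mn(OAc)3·2H2O (10 mol%), t-BuOOH (5 equiv), 3 Å MS, EtOAc, rt
Reagents that add atoms: tert-butyl hydroperoxide, CC(C)(C)OO
Why: Radical allylic oxidation converts the ring CH2 at C3' next to the trisubstituted alkene into the enone under neutral conditions, which avoids epimerising the γ-stereocentre C6'.

Step 8
Reactants: 14 (2E,4E)-3-methyl-5-[(1R)-2,6,6-trimethyl-4-oxocyclohex-2-en-1-yl]penta-2,4-dienenitrile
Product: 15 (2E,4E)-5-[(1R,4R)-4-hydroxy-2,6,6-trimethylcyclohex-2-en-1-yl]-3-methylpenta-2,4-dienenitrile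
Conditions: KBH(s-Bu)3, THF, −78 °C; H2O; minor cis epimer removed by chromatography
Reagents that add atoms: none
Why: 1,2-Reduction of the enone by the bulky borohydride takes the equatorial path, away from the axial methyl of the gem-dimethyl group that sits anti to the pseudoaxial C6' side chain, so the hydroxyl ends up pseudoaxial and trans to the side chain (3'R, controlled by C6').

Step 9
Reactants: 15 (2E,4E)-5-[(1R,4R)-4-hydroxy-2,6,6-trimethylcyclohex-2-en-1-yl]-3-methylpenta-2,4-dienenitrile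
Product: 17 (2E,4E)-5-[(1R,4R)-4-hydroxy-2,6,6-trimethylcyclohex-2-en-1-yl]-3-methylpenta-2,4-dienal, via aldimine 16 (not isolated)
Conditions: i-Bu2AlH (2.5 equiv), CH2Cl2, −78 → −40 °C; aq. KNaC4H4O6, then wet SiO2
Reagents that add atoms: water, O
Why: Partial reduction of the nitrile to the aluminated aldimine and its non-acidic hydrolysis give the dienal without touching the acid-sensitive allylic alcohol or either stereocentre.

Step 10
Reactants: 18 (2E,4E,6E)-2,7-dimethylocta-2,4,6-trienedial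
Product: 19 (2E,4E,6E)-2,7-dimethylocta-2,4,6-triene-1,8-diol
Conditions: NaBH4, MeOH/THF, 0 °C
Reagents that add atoms: none
Why: Borohydride 1,2-reduction of both enal carbonyls gives the bis-allylic diol with the triene geometry unchanged.

Step 11
Reactants: 19 (2E,4E,6E)-2,7-dimethylocta-2,4,6-triene-1,8-diol
Product: 20 [(2E,4E,6E)-2,7-dimethylocta-2,4,6-triene-1,8-diyl]bis(triphenylphosphonium) dibromide
Conditions: PPh3·HBr (2.1 equiv), MeOH/CH2Cl2, rt, dark
Reagents that add atoms: triphenylphosphine hydrobromide, [Br-].[PH+](c1ccccc1)(c1ccccc1)c1ccccc1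
Why: Acid-mediated ionisation of the primary allylic alcohols and capture of the allylic cations by triphenylphosphine at the unhindered termini is the standard phosphonium salt formation.

Step 12
Reactants: 17 (2E,4E)-5-[(1R,4R)-4-hydroxy-2,6,6-trimethylcyclohex-2-en-1-yl]-3-methylpenta-2,4-dienal; 20 [(2E,4E,6E)-2,7-dimethylocta-2,4,6-triene-1,8-diyl]bis(triphenylphosphonium) dibromide
Product: 22 [(2E,4E,6E,8E,10E,12E)-13-[(1R,4R)-4-hydroxy-2,6,6-trimethylcyclohex-2-en-1-yl]-2,7,11-trimethyltrideca-2,4,6,8,10,12-hexaen-1-yl]triphenylphosphonium bromide, via mono-ylide 21 (not isolated)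
Conditions: 20 (3 equiv), NaOMe (1.0 equiv), MeOH/CH2Cl2, −10 °C → rt, Ar, dark; SiO2 (CH2Cl2/MeOH), excess 20 recovered
Reagents that add atoms: none
Why: In this Wittig olefination one equivalent of base gives essentially the mono-ylide (a second deprotonation would place two carbanions on one triene), and excess salt suppresses double condensation; the new C11'=C12' bond forms as an E/Z mixture that is equilibrated in step 13.

Step 13
Reactants: 22 [(2E,4E,6E,8E,10E,12E)-13-[(1R,4R)-4-hydroxy-2,6,6-trimethylcyclohex-2-en-1-yl]-2,7,11-trimethyltrideca-2,4,6,8,10,12-hexaen-1-yl]triphenylphosphonium bromide; 11 (2E,4E)-3-methyl-5-[(1R,2S,4S)-1,2,4-trihydroxy-2,6,6-trimethylcyclohexyl]penta-2,4-dienal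
Product: 24 (all-E)-(3S,5S,6R,3'R,6'R)-5,6-dihydro-β,ε-carotene-3,5,6,3'-tetrol (5,6-dihydroxylutein), via C25 ylide 23 (not isolated)
Conditions: NaOMe (1.3 equiv), MeOH/CH2Cl2, 0 °C → rt, Ar, dark; then reflux in EtOAc under Ar (Z → E), crystallisation
Reagents that add atoms: none
Why: The second Wittig olefination joins the halves under protic conditions that tolerate the four free hydroxyls, heating converts the sterically hindered 11Z and 11'Z isomers into the all-E polyene, and all five stereocentres are remote from the reacting carbons.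

## Compound list

1 | (4R,6R)-4-hydroxy-2,2,6-trimethylcyclohexan-1-one ((4R,6R)-actinol) | O=C1C(C)(C)C[C@H](O)C[C@H]1C | starting material
2 | tert-butyl (1R,5R)-3,3,5-trimethyl-4-oxocyclohexyl carbonate | O=C1C(C)(C)C[C@H](OC(=O)OC(C)(C)C)C[C@H]1C | intermediate
3 | lithium (4R)-4-(tert-butoxycarbonyloxy)-2,6,6-trimethylcyclohex-1-en-1-olate | [Li+].[O-]C1=C(C)C[C@@H](OC(=O)OC(C)(C)C)CC1(C)C | intermediate (not isolated)
4 | tert-butyl [(1R)-4-(tert-butyldimethylsilyloxy)-3,5,5-trimethylcyclohex-3-en-1-yl] carbonate | CC1=C(O[Si](C)(C)C(C)(C)C)C(C)(C)C[C@H](OC(=O)OC(C)(C)C)C1 | intermediate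
5 | bridged 2-tert-butoxy-1,3-dioxan-2-ylium cation (3,5-cis-fused on the 6-ketone; cation of 6 carrying O-tert-butyl) | O=C1C(C)(C)C[C@H]2C[C@]1(C)OC(OC(C)(C)C)=[O+]2 | intermediate (not isolated)
6 | (1S,5S)-1,7,7-trimethyl-2,4-dioxabicyclo[3.3.1]nonane-3,8-dione | O=C1C(C)(C)C[C@H]2C[C@]1(C)OC(=O)O2 | intermediate
7 | (2E)-3-methylpent-2-en-4-yn-1-ol | OC/C=C(C)/C#C | starting material
8 | dilithium (2E)-3-methylpent-2-en-4-yn-5-id-1-olate | [Li+].[Li+].[O-]C/C=C(C)/C#[C-] | intermediate (not isolated)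
9 | dilithium (1S,5S,8S)-1,7,7-trimethyl-8-[(3E)-3-methyl-5-oxidopent-3-en-1-yn-1-yl]-3-oxo-2,4-dioxabicyclo[3.3.1]nonan-8-olate | [Li+].[Li+].[O-]C/C=C(C)/C#C[C@@]1([O-])C(C)(C)C[C@H]2C[C@]1(C)OC(=O)O2 | intermediate (not isolated)
10 | (1R,2S,4S)-1-[(1E,3E)-5-hydroxy-3-methylpenta-1,3-dien-1-yl]-2,6,6-trimethylcyclohexane-1,2,4-triol | OC/C=C(C)/C=C/[C@@]1(O)C(C)(C)C[C@H](O)C[C@]1(C)O | intermediate
11 | (2E,4E)-3-methyl-5-[(1R,2S,4S)-1,2,4-trihydroxy-2,6,6-trimethylcyclohexyl]penta-2,4-dienal | O=C/C=C(C)/C=C/[C@@]1(O)C(C)(C)C[C@H](O)C[C@]1(C)O | intermediate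
12 | (3E)-4-[(1R)-2,6,6-trimethylcyclohex-2-en-1-yl]but-3-en-2-one ((R)-α-ionone) | CC1=CCCC(C)(C)[C@H]1/C=C/C(C)=O | starting material
13 | (2E,4E)-3-methyl-5-[(1R)-2,6,6-trimethylcyclohex-2-en-1-yl]penta-2,4-dienenitrile | CC1=CCCC(C)(C)[C@H]1/C=C/C(C)=C/C#N | intermediate
14 | (2E,4E)-3-methyl-5-[(1R)-2,6,6-trimethyl-4-oxocyclohex-2-en-1-yl]penta-2,4-dienenitrile | CC1=CC(=O)CC(C)(C)[C@H]1/C=C/C(C)=C/C#N | intermediate
15 | (2E,4E)-5-[(1R,4R)-4-hydroxy-2,6,6-trimethylcyclohex-2-en-1-yl]-3-methylpenta-2,4-dienenitrile | CC1=C[C@H](O)CC(C)(C)[C@H]1/C=C/C(C)=C/C#N | intermediate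
16 | (2E,4E)-5-[(1R,4R)-4-hydroxy-2,6,6-trimethylcyclohex-2-en-1-yl]-3-methylpenta-2,4-dien-1-imine (formed as its N-aluminium derivative) | CC1=C[C@H](O)CC(C)(C)[C@H]1/C=C/C(C)=C/C=N | intermediate (not isolated)
17 | (2E,4E)-5-[(1R,4R)-4-hydroxy-2,6,6-trimethylcyclohex-2-en-1-yl]-3-methylpenta-2,4-dienal | CC1=C[C@H](O)CC(C)(C)[C@H]1/C=C/C(C)=C/C=O | intermediate
18 | (2E,4E,6E)-2,7-dimethylocta-2,4,6-trienedial | O=C/C(C)=C/C=C/C=C(C)/C=O | starting material
19 | (2E,4E,6E)-2,7-dimethylocta-2,4,6-triene-1,8-diol | OC/C(C)=C/C=C/C=C(C)/CO | intermediate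
20 | [(2E,4E,6E)-2,7-dimethylocta-2,4,6-triene-1,8-diyl]bis(triphenylphosphonium) dibromide | [Br-].[Br-].c1ccccc1[P+](c1ccccc1)(c1ccccc1)C/C(C)=C/C=C/C=C(C)/C[P+](c1ccccc1)(c1ccccc1)c1ccccc1 | intermediate
21 | mono-ylide of 20: [(2E,4E,6E)-2,7-dimethyl-8-(triphenylphosphoranylidene)octa-2,4,6-trien-1-yl]triphenylphosphonium bromide | [Br-].c1ccccc1P(c1ccccc1)(c1ccccc1)=C/C(C)=C/C=C/C=C(C)/C[P+](c1ccccc1)(c1ccccc1)c1ccccc1 | intermediate (not isolated)
22 | [(2E,4E,6E,8E,10E,12E)-13-[(1R,4R)-4-hydroxy-2,6,6-trimethylcyclohex-2-en-1-yl]-2,7,11-trimethyltrideca-2,4,6,8,10,12-hexaen-1-yl]triphenylphosphonium bromide (drawn 8E; obtained with some 8Z, i.e. 11'Z) | CC1=C[C@H](O)CC(C)(C)[C@H]1/C=C/C(C)=C/C=C/C(C)=C/C=C/C=C(C)/C[P+](c1ccccc1)(c1ccccc1)c1ccccc1.[Br-] | intermediate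
23 | ylide of 22: (1R,4R)-3,5,5-trimethyl-4-[(1E,3E,5E,7E,9E,11E)-3,7,12-trimethyl-13-(triphenylphosphoranylidene)trideca-1,3,5,7,9,11-hexaen-1-yl]cyclohex-2-en-1-ol | CC1=C[C@H](O)CC(C)(C)[C@H]1/C=C/C(C)=C/C=C/C(C)=C/C=C/C=C(C)/C=P(c1ccccc1)(c1ccccc1)c1ccccc1 | intermediate (not isolated)
24 | (all-E)-(3S,5S,6R,3'R,6'R)-5,6-dihydro-β,ε-carotene-3,5,6,3'-tetrol (5,6-dihydroxylutein) | CC1=C[C@H](O)CC(C)(C)[C@H]1/C=C/C(C)=C/C=C/C(C)=C/C=C/C=C(C)/C=C/C=C(C)/C=C/[C@@]1(O)C(C)(C)C[C@H](O)C[C@]1(C)O | target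

## Summary

Total step count: 13. Longest linear sequence: 6 steps (steps 1–5 and 13; the ε-end branch, steps 6–9, 12 and 13, is equally long).

Three steps most likely to fail:

Step 3 (the proposed new anodic carbonate transfer). The radical cation may instead lose a proton to give the enone, lose the silyl group before it is trapped, or be trapped by methanol; the bridged ring also forces the carbonate into an axial position next to a gem-dimethyl group. The fallback uses known chemistry and sets out from 2. LiN(i-Pr)2 and Me3SiCl give tert-butyl [(1R)-3,5,5-trimethyl-4-(trimethylsilyloxy)cyclohex-3-en-1-yl] carbonate F1. Dye-sensitised photooxygenation (O2, tetraphenylporphyrin, visible light, CH2Cl2, −78 °C) is the known silatropic ene reaction of singlet oxygen with silyl enol ethers; it attacks the face anti to the pseudoaxial ring methyl, which is the face of the carbonate, and gives tert-butyl (1S,3S)-3,5,5-trimethyl-4-oxo-3-(trimethylsilylperoxy)cyclohexyl carbonate F2. PPh3 in MeOH reduces and desilylates it to tert-butyl (1S,3S)-3-hydroxy-3,5,5-trimethyl-4-oxocyclohexyl carbonate F3. Catalytic KOt-Bu in THF then closes the bridged carbonate by intramolecular transcarbonation, which only the 3,5-cis isomer can do, and the route is rejoined at 6.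

Step 4 (one-pot acetylide addition and hydride reduction on a hindered bicyclic ketone). The dianion may react sluggishly or attack the carbonate, and the hydride step on the unprotected enyne may over-reduce. The fallback sets out from 6. The small nucleophile LiC≡CSiMe3 with CeCl3 (THF, −78 °C) gives (1S,5S,8S)-8-hydroxy-1,7,7-trimethyl-8-[(trimethylsilyl)ethynyl]-2,4-dioxabicyclo[3.3.1]nonan-3-one F4, which is isolated. K2CO3 in MeOH removes the silyl group and the carbonate to give (1S,2S,4S)-1-ethynyl-2,6,6-trimethylcyclohexane-1,2,4-triol F5. Sonogashira coupling with (E)-3-iodobut-2-en-1-ol (PdCl2(PPh3)2, CuI, i-Pr2NH) builds the C8–C9 bond and gives (1S,2S,4S)-1-[(3E)-5-hydroxy-3-methylpent-3-en-1-yn-1-yl]-2,6,6-trimethylcyclohexane-1,2,4-triol F6. NaAlH2(OCH2CH2OMe)2 in THF then gives the E-alkene, and the route is rejoined at 10.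

Step 12 (mono-olefination of the symmetrical bis-salt). Double condensation and the separation of two phosphonium salts may cut the yield. The fallback sets out from 19 and replaces the salts by neutral phosphonates. PBr3 gives (2E,4E,6E)-1,8-dibromo-2,7-dimethylocta-2,4,6-triene F7. Arbuzov reaction with P(OEt)3 gives tetraethyl [(2E,4E,6E)-2,7-dimethylocta-2,4,6-triene-1,8-diyl]bis(phosphonate) F8. Horner–Wadsworth–Emmons reaction of excess F8 with 17 (KOt-Bu, THF, −30 °C) gives diethyl [(2E,4E,6E,8E,10E,12E)-13-[(1R,4R)-4-hydroxy-2,6,6-trimethylcyclohex-2-en-1-yl]-2,7,11-trimethyltrideca-2,4,6,8,10,12-hexaen-1-yl]phosphonate F9, which is purified on silica. A second Horner–Wadsworth–Emmons reaction of F9 with 11 (excess KOt-Bu, THF) rejoins the route at 24.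

Further compounds
F1 | step 3 | tert-butyl [(1R)-3,5,5-trimethyl-4-(trimethylsilyloxy)cyclohex-3-en-1-yl] carbonate | CC1=C(O[Si](C)(C)C)C(C)(C)C[C@H](OC(=O)OC(C)(C)C)C1
F2 | step 3 | tert-butyl (1S,3S)-3,5,5-trimethyl-4-oxo-3-(trimethylsilylperoxy)cyclohexyl carbonate | O=C1C(C)(C)C[C@H](OC(=O)OC(C)(C)C)C[C@]1(C)OO[Si](C)(C)C
F3 | step 3 | tert-butyl (1S,3S)-3-hydroxy-3,5,5-trimethyl-4-oxocyclohexyl carbonate | O=C1C(C)(C)C[C@H](OC(=O)OC(C)(C)C)C[C@]1(C)O
F4 | step 4 | (1S,5S,8S)-8-hydroxy-1,7,7-trimethyl-8-[(trimethylsilyl)ethynyl]-2,4-dioxabicyclo[3.3.1]nonan-3-one | C[Si](C)(C)C#C[C@@]1(O)C(C)(C)C[C@H]2C[C@]1(C)OC(=O)O2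
F5 | step 4 | (1S,2S,4S)-1-ethynyl-2,6,6-trimethylcyclohexane-1,2,4-triol | C#C[C@@]1(O)C(C)(C)C[C@H](O)C[C@]1(C)O
F6 | step 4 | (1S,2S,4S)-1-[(3E)-5-hydroxy-3-methylpent-3-en-1-yn-1-yl]-2,6,6-trimethylcyclohexane-1,2,4-triol | OC/C=C(C)/C#C[C@@]1(O)C(C)(C)C[C@H](O)C[C@]1(C)O
F7 | step 12 | (2E,4E,6E)-1,8-dibromo-2,7-dimethylocta-2,4,6-triene | BrC/C(C)=C/C=C/C=C(C)/CBr
F8 | step 12 | tetraethyl [(2E,4E,6E)-2,7-dimethylocta-2,4,6-triene-1,8-diyl]bis(phosphonate) | CCOP(=O)(OCC)C/C(C)=C/C=C/C=C(C)/CP(=O)(OCC)OCC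
F9 | step 12 | diethyl [(2E,4E,6E,8E,10E,12E)-13-[(1R,4R)-4-hydroxy-2,6,6-trimethylcyclohex-2-en-1-yl]-2,7,11-trimethyltrideca-2,4,6,8,10,12-hexaen-1-yl]phosphonate | CC1=C[C@H](O)CC(C)(C)[C@H]1/C=C/C(C)=C/C=C/C(C)=C/C=C/C=C(C)/CP(=O)(OCC)OCC
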